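Before we put a charge through the tank or the slow feed, we want to know whether either buys selectivity over the plain batch.

| flask | starting material | catalyst | remark | time |
|---|---|---|---|---|
| Friday's | 0.25 M | 0.5 mol% | run made earlier |  |
| Monday's | 0.25 M | 0.34 mol% | run made earlier |  |
| Sunday's | 0.25 M | 0.75 mol% | run made earlier |  |
| autumn | 0.25 M | 0.5 mol% | everything together in a closed stirred flask, run for 40 min | 40 min |
| noon | 0.25 M | 0.5 mol% | a single well-mixed tank run continuously and read at steady state, 40 min in it on average |  |
| dusk | 0.25 M (fed, over 32.0 min) | 0.5 mol% | all but starting material at the start; starting material goes in evenly over 32.0 min, the run ends at 40 min | 40 min |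

| run | time / min | target / % | isomer of the product / % |
|---|---|---|---|
| Friday's | 2.00 | 0 | 0 |
| Friday's | 3.00 | 1.8 | 1.3 |
| Friday's | 4.00 | 2.8 | 0 |
| Friday's | 6.00 | 4.2 | 0 |
| Friday's | 10.0 | 3.9 | 0.1 |
| Friday's | 15.0 | 8.6 | 0 |
| Friday's | 25.0 | 13.4 | 0 |
| Monday's | 3.00 | 0.2 | 0.9 |
| Monday's | 6.00 | 1.6 | 0.2 |
| Monday's | 10.0 | 5.0 | 0 |
| Monday's | 15.0 | 5.4 | 1.1 |
| Monday's | 20.0 | 8.3 | 1.3 |
| Monday's | 25.0 | 8.3 | 1.1 |
| Sunday's | 2.00 | 2.1 | 0 |
| Sunday's | 3.00 | 2.1 | 0 |
| Sunday's | 4.00 | 1.6 | 0 |
| Sunday's | 6.00 | 5.2 | 1.3 |
| Sunday's | 10.0 | 8.5 | 2.2 |
| Sunday's | 15.0 | 13.2 | 0 |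
| Sunday's | 25.0 | 18.9 | 0.5 |

(scatter of a reading: 1 percentage point)

- the stated concentrations are those of everything mixed, before any reaction; amounts are the same in each set-up
- the analysis behind the earlier runs scatters by 1 percentage point, standard deviation
- the feed brings no volume worth counting
- the earlier runs were made in a closed, stirred flask

1. the set-up with the highest share of target in all that became target or isomer of the product, at the outlet or at the end ("none" if the first two lie within 2 percentage points) (autumn / noon / dusk / none)
2. share of target in all that became target or isomer of the product, at the outlet or at the end, autumn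
3. share of target in all that became target or isomer of the product, at the outlet or at the end, noon
4. share of target in all that became target or isomer of the product, at the outlet or at the end, dusk

Let ΣP and ΣQ be the percentages of target and of isomer of the product, each summed over the 20 readings of the three runs, and let S be the selectivity ΣP/(ΣP+ΣQ). Which numbers must we know well?

The loading need not be known closely. At 25.0 min, from Monday's run to Sunday's, catalyst rises by a factor 2.21 and target by 2.28, so target reads as first order in catalyst. The isomer lies too near the scatter to show its own order. We take it as the same, and then catalyst concentration and time cancel out of S.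

Every run stood at 0.25 M, so the order in starting material is unread. We assume target and isomer share it, and on that assumption S carries to all three set-ups.

That leaves the sums, ΣP = 115 % and ΣQ = 10.0 %. Each carries a standard deviation of 4.5 percentage points. That error moves S by 0.28 points on ΣP but by 3.2 points on ΣQ, so the isomer sum is the number that matters.

S = ΣP/(ΣP+ΣQ) = 92.0 %
low end, ΣQ one deviation up: 88.8 %

We carry this pooled share of target to autumn, noon and dusk alike, so our verdict is that no set-up wins.

The forecast gives 94 %, 94 % and 94 %, verdict none, higher than our S, holding that “Nothing shows that the tank or the slow feed would shift the selectivity”.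

The simulation gives 90.6 % for autumn, 90.6 % for noon and 90.7 % for dusk, verdict none.

    other conformer ⇌ dormant form (K = 2.30, k = 3.80 × 10⁻⁴ s⁻¹)
    starting material ⇌ other conformer (K = 0.280, k = 0.00410 s⁻¹)
    catalyst + other conformer → catalyst + isomer of the product (k = 0.0390 M⁻¹ s⁻¹)
    starting material + catalyst → catalyst + target (k = 0.100 M⁻¹ s⁻¹)

Autumn's 90.6 % lies 1.4 points below S and above its low end. On the neighbour of dusk charged with 0.62 M, S sets beside that flask's 27.2 % target an expected 2.37 % isomer of the product, and the flask holds 2.77 %. Dusk has not come to rest at 40.0 min, with 60.9 % starting material beside 12.4 % target. By 400 min dusk holds 8.61 % starting material, 72.3 % target and 7.84 % isomer of the product, and its share has moved from 90.7 % to 90.2 %.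

The runs come from a simulation on assumed constants.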